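Carry 2.81: this is the selectivity factor, the left-handed rate constant with reagent over the right-handed one. You read it from the first green reading as the logarithm of the unreacted part of the left hand's own charge over the same logarithm for the right hand. Green is the run to use, since it holds more impurity than catalyst.

in all of them: racemization catalyst 10 µM
- blue: left-handed substrate 10 mM; right-handed substrate 10 mM; reagent 20 mM; impurity 6.5 µM; run made earlier
- amber: left-handed substrate 10 mM; right-handed substrate 10 mM; reagent 20 mM; impurity 9.8 µM; run made earlier
- green: left-handed substrate 5 mM; right-handed substrate 5 mM; reagent 20 mM; impurity 13 µM; run made earlier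
- flask: left-handed substrate 10 mM; right-handed substrate 10 mM; reagent 20.0 mM; impurity 13 µM; time 10 d

| run | time / d | left-handed product / % | right-handed product / % |
|---|---|---|---|
| blue | 1.04 | 39.3 | 19.9 |
| blue | 2.00 | 44.6 | 26.0 |
| blue | 5.00 | 49.9 | 35.4 |
| blue | 12.0 | 51.3 | 42.0 |
| amber | 1.67 | 44.1 | 23.6 |
| amber | 4.00 | 47.7 | 32.6 |
| amber | 8.00 | 49.6 | 38.7 |
| amber | 12.0 | 49.7 | 42.2 |
| green | 1.67 | 46.3 | 30.2 |
| green | 4.00 | 49.4 | 42.4 |
| green | 8.00 | 50.4 | 49.0 |
| green | 12.0 | 50.6 | 49.8 |

(scatter of a reading: 0.5 percentage points)

- reagent is single-handed; left-handed substrate and right-handed substrate are mirror images of each other, charged as a racemate, each of them at the stated concentration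
- what was read earlier has a scatter of 0.5 percentage points, one standard deviation
- an excess is the difference of the two amounts in percent of their sum
- an excess is below zero if the other one leads
- the handed part of reagent does not stay in what it makes, so the products of the two hands are mirror images too

- left-handed product and right-handed product together, in percent of the left-handed substrate and right-handed substrate charged together, at 10 d
- excess of left-handed product over right-handed product in the product at 10 d
- whether the exchange between left-handed substrate and right-handed substrate keeps pace with the reaction: how far the product's excess at 10 d gets from its value without exchange to its value with instant exchange (above 80% keeps pace, below 20% hardly takes part, else lags behind)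

Build the flask up, starting with reagent and the two hands, with no catalyst yet. Both rates carry the same [reagent], so it cancels:

part of left hand unreacted = (part of right hand unreacted)^2.81

The flask's charge holds 20.0 mM of reagent against 20.0 mM of both substrates, so in this step [reagent] = [left-handed substrate] + [right-handed substrate] throughout. Once nearly all of the left hand has reacted, the rate is close to k[right-handed substrate]², which integrates to:

1/[right-handed substrate] grows by k per day

Amber has the same substrate and reagent charges, and nearly all of its left hand has reacted by 4.00 d. Its [right-handed substrate] reads 3.48 mM there and 1.56 mM at 12.0 d, so k reads 0.0442 L mmol⁻¹ d⁻¹. Starting the flask from amber's reading at 4.00 d, I get for 10 d: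

[right-handed substrate] = 1.81 mM, [left-handed substrate] = 0.0819 mM

That makes my yield 90.5% and my excess 9.54%.

Now add the catalyst: exchange shows as left-handed product above half of the charge. Blue reads 1.3 percentage points above that at 12.0 d, with 3.50 µM of catalyst above impurity in its charge. Amber, with 0.200 µM above, reads 49.7% at 12.0 d.

Last comes the impurity. The flask has more of it than catalyst, so I leave my numbers as they are and expect exchange to hardly take part.

The forecast says 91%, 9.5% and hardly takes part, on the ground of “the impurity titrating the catalyst about 1:1”.

The flask gives 90.5%, 9.83% and hardly takes part, at 0.31% of the way.

    reagent + right-handed substrate → right-handed product (k = 1.60 L mol⁻¹ h⁻¹)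
    racemization catalyst + impurity → spent catalyst B (k = 3.60 × 10⁵ L mol⁻¹ h⁻¹)
    2 racemization catalyst → spent catalyst A (k = 48000 L mol⁻¹ h⁻¹)
    reagent + left-handed substrate → left-handed product (k = 4.80 L mol⁻¹ h⁻¹)
    left-handed substrate + racemization catalyst ⇌ right-handed substrate + racemization catalyst, rate k5*[racemization catalyst]*[left-handed substrate] forward; the back reaction follows from the equilibrium constant (k = 3200 L mol⁻¹ h⁻¹)

In this flask the racemization catalyst stands at 0% by 1.00 d, as 88.1% spent catalyst B and 11.9% spent catalyst A, with 32.2% of the impurity's charge left. At 10.0 d the 18% of its own charge of right-handed substrate left gives 0.854% of the left hand's charge by the rule, against 0.62% in this flask. The same flask with 8.0 mM of reagent has reagent as the limiting reagent, with 0.018% of its charge left at 10.0 d. In that flask the 76% of the right hand's charge left gives 46.2% of the left hand's charge against 44%, and an excess of 38.3% against 40.1%.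

The earlier runs and the new flask were computed for substances that don't exist; the scatter is artificial.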